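Readings and results are simulated with made-up constants.

The incoming ligand is the setting I turn first. By hand, the complex with one exchanged should rise in step with its charge, so going from ash to oak, 6.25 times the charge should give as many times the reading. At 3.00 min it gives 1.65 times, from 15.4% to 25.4% of the starting complex charged.

Time comes next. By hand, waiting gives more, yet ash falls from 17.3% at 0.833 min to 15.4%, and oak from 32.3% at 0.417 min to 25.4%. I read the end value as what remains after a peak, and the proposed step to homo dimer is the one with a single arrow.

By hand, more leaving ligand pushes both exchanges back. Ash and oak both hold 5 equiv, as the new flasks hold 5.00 equiv, so these readings can't show that.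

the same everywhere: starting complex 0.50 mM
- ash: incoming ligand 0.48 equiv; leaving ligand 5 equiv; run made earlier
- oak: incoming ligand 3 equiv; leaving ligand 5 equiv; run made earlier
- zeta: incoming ligand 0.800 equiv; leaving ligand 5.00 equiv; time 3.0 min
- beta: incoming ligand 1.20 equiv; leaving ligand 5.00 equiv; time 3.0 min
- gamma: incoming ligand 4.00 equiv; leaving ligand 5.00 equiv; time 3.0 min

| run | time / min | complex with one exchanged / % |
|---|---|---|
| ash | 0.250 | 15.5 |
| ash | 0.833 | 17.3 |
| ash | 1.33 | 16.8 |
| ash | 2.00 | 16.6 |
| ash | 3.00 | 15.4 |
| oak | 0.250 | 31.5 |
| oak | 0.417 | 32.3 |
| oak | 0.833 | 31.2 |
| oak | 1.50 | 29.0 |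
| oak | 3.00 | 25.4 |

(each reading ± 0.3 percentage points)

- steps that have been proposed: starting complex + incoming ligand <-> leaving ligand + complex with one exchanged; complex with one exchanged + incoming ligand <-> leaving ligand + complex with two exchanged; 2 incoming ligand -> homo dimer

So I go to logarithms at the fixed time. The charge climbs 0.796 of a decade and the reading 0.217 of a decade. Their quotient, read from two readings each good to 0.3 percentage points, is 0.273. I call it the charge exponent, the decades of end reading gained per decade of incoming ligand charged, an apparent order.

Anchored on ash, it gives me 17.7% for zeta and 19.8% for beta. For gamma it gives 27.5%, an extrapolation, since gamma's charge is larger than oak's.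

1. amount of complex with one exchanged at the end, in percent of the starting complex charged, for each flask in turn (zeta, beta, gamma)

The forecast, higher than mine in zeta and lower in gamma, reads 20%, 23% and 26%, on the ground that “dimerisation slowly drains free incoming ligand”.

The flasks give 18.7%, 21.0% and 26.6% in zeta, beta and gamma, from this scheme:

    starting complex + incoming ligand ⇌ leaving ligand + complex with one exchanged (K = 36.0, k = 140 L mol⁻¹ s⁻¹)
    complex with one exchanged + incoming ligand ⇌ leaving ligand + complex with two exchanged (K = 11.0, k = 76.0 L mol⁻¹ s⁻¹)
    2 incoming ligand → homo dimer (k = 340 L mol⁻¹ s⁻¹)

My line lies 1.00 point under zeta and 0.90 points over gamma. In zeta at the end, the complex with one exchanged is made at 0.136 of the rate at which it is used up, each step taken net, so it is still falling. Started from zeta's own value, the exponent gives 20.9% for beta, which stands at 21.0%.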